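**Plan**

- Retrosynthesis (labdane numbering): the C7 and C15 acetates are removed; the C7 carbinol goes back to a C7 ketone and the C9–C11 bond is cut, giving a side-chain organolithium and a ring-B vinylogous ester (C9=O, C7–OMe); the C6 carbinol goes back to a ketone; last, the two ring-A bonds C10–C1 and C5–C4 are cut together.
- Enabling feature: ring B (C5–C10) carries oxygen at C6 and C7 and the side chain at C9, para to C6, so at the quinone oxidation level it is 2-methoxy-3,5-dimethyl-1,4-benzoquinone, whose only trisubstituted C=C is the C5–C10 edge shared with ring A; C1–C4 with the C4 gem-dimethyl group is 4-methylpenta-1,3-diene.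
- Forward: ring B is made first as the quinone; ring A is closed last by a catalytic enantioselective Diels–Alder reaction; ring-A hydrogenation, C5 epimerisation and C6 reduction follow; the C11–C15 chain is added at C9 and acid transposes the carbonyl to C7 (C8=C9 formed); C7 reduction and a selective double acetylation finish.
- Stereochemistry: C10 from the chiral Lewis acid in the cycloaddition; C5 by base equilibration to the trans-decalin; C6 by α-face hydride attack (β face blocked by the C10 and C4β methyls); C7 by hydride delivery from the 6β-hydroxyl; 13Z from commercial (2Z)-3-methylpent-2-en-4-yn-1-ol; the hindered 6β-hydroxyl is never protected.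

Key step: step 4

Assumption: the (R)-configured catalyst of step 4 is taken to direct the diene to the quinone face that gives 10S, as its coordination model suggests; the (S)-catalyst is equally available and would be used if the sense is the opposite.

Step 1
Reactants: 1 2,6-dimethyl-1,4-benzoquinone
Product: 2 rac-1,3-dimethyl-7-oxabicyclo[4.1.0]hept-3-ene-2,5-dione (mono-epoxide of 1)
Conditions: H2O2 (30 % aq., 1.0 equiv), Na2CO3 (cat.), EtOH–H2O, 0 °C
Reagents that add atoms: hydrogen peroxide, OO
Why: Weitz–Scheffer nucleophilic epoxidation of the electron-poor quinone C=C by hydroperoxide anion; the two C=C bonds of 1 are equivalent and one equivalent of oxidant should stop at the mono-epoxide.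

Step 2
Reactants: 2 rac-1,3-dimethyl-7-oxabicyclo[4.1.0]hept-3-ene-2,5-dione
Product: 3 3-hydroxy-2,6-dimethyl-1,4-benzoquinone
Conditions: conc. H2SO4, 0 °C → rt; then ice–water
Reagents that add atoms: none
Why: acid-induced opening of the oxirane with loss of the proton on the CH epoxide carbon and enolisation, the benzoquinone counterpart of the classical epoxynaphthoquinone to hydroxynaphthoquinone isomerisation, can place the hydroxyl only on the carbon that carried hydrogen.

Step 3
Reactants: 3 3-hydroxy-2,6-dimethyl-1,4-benzoquinone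
Product: 4 2-methoxy-3,5-dimethyl-1,4-benzoquinone (quinone C1, C2, C3, C4, C5, C6 become labdane C6, C7, C8, C9, C10, C5)
Conditions: MeI, Ag2O, CH2Cl2, rt, dark
Reagents that add atoms: iodomethane, CI
Why: O-methylation of the hydroxyquinone, a vinylogous acid, with silver-assisted iodomethane is standard and leaves the quinone untouched.

Step 4
Reactants: 4 2-methoxy-3,5-dimethyl-1,4-benzoquinone; 5 4-methylpenta-1,3-diene
Product: 6 (4aS,8aR)-2-methoxy-3,4a,8,8-tetramethyl-4a,5,8,8a-tetrahydronaphthalene-1,4-dione (cis-fused adduct; 5β-H, 10β-CH3, C2=C3 in ring A)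
Conditions: (R)-3,3-diphenyl-1-(2-methylphenyl)tetrahydro-1H,3H-pyrrolo[1,2-c][1,3,2]oxazaborole protonated with HN(SO2CF3)2 (20 mol %), excess diene, CH2Cl2, −78 → −20 °C
Reagents that add atoms: none
Why: The protonated oxazaborolidine should bind the C6 carbonyl of 4 at the lone pair syn to the vinylic C5–H, the only such site because the C9 carbonyl is flanked on both sides by methyl-bearing carbons, which makes methyl-bearing C10 the electrophilic β-carbon, so that the unsubstituted, most nucleophilic terminus of the diene bonds to it first in a concerted but strongly asynchronous [4+2] cycloaddition whose developing positive charge sits on the gem-dimethyl allyl terminus that then closes on C5. The closest known reaction type is the chiral-Lewis-acid-catalysed Diels–Alder reaction of methyl- and methoxy-substituted 1,4-benzoquinones with 2-substituted and (E)-1-substituted butadienes, which forms angular-methyl quaternary centres; a diene with a fully substituted terminus is a more demanding member of the same class. Ring A closes by suprafacial [4+2] addition across C5=C10, forming C10–C1 and C5–C4 at once and leaving C2=C3. The C10 configuration is set by the catalyst, which shields one face of the bound quinone, and C5 is necessarily cis to it (corrected in step 5), while endo or exo approach is without consequence because C1 and C4 carry no stereocentre. The step needs site selectivity (C5=C10, not C7=C8), secured by the methoxy and methyl groups that make C7=C8 tetrasubstituted and electron-rich, and regioselectivity, secured by the match of the C10 β-carbon with the unsubstituted diene terminus, which also keeps the quaternary carbons C4 and C10 apart. The low reactivity of a diene with a cis-methyl terminus is offset by the cationic Lewis acid, an excess of the diene and the asynchronous transition state.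

Step 5
Reactants: 6 (4aS,8aR)-2-methoxy-3,4a,8,8-tetramethyl-4a,5,8,8a-tetrahydronaphthalene-1,4-dione
Product: 8 (4aS,8aS)-2-methoxy-3,4a,8,8-tetramethyl-4a,5,6,7,8,8a-hexahydronaphthalene-1,4-dione (trans-fused; 5α-H, 10β-CH3), via cis-fused saturated dione 7 (not isolated)
Conditions: H2 (1 atm), RhCl(PPh3)3 (5 mol %), C6H6–EtOH, rt; then DBU (0.3 equiv), CH2Cl2, rt
Reagents that add atoms: none
Why: the rhodium catalyst should hydrogenate only the cis-disubstituted ring-A alkene and not the tetrasubstituted, donor-substituted enedione alkene, and catalytic DBU then equilibrates C5 (α to the C6 ketone) through its enolate to the more stable trans-decalin with a chair ring A.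

Step 6
Reactants: 8 (4aS,8aS)-2-methoxy-3,4a,8,8-tetramethyl-4a,5,6,7,8,8a-hexahydronaphthalene-1,4-dione
Product: 9 (4S,4aS,8aS)-4-hydroxy-3-methoxy-2,5,5,8a-tetramethyl-4a,5,6,7,8,8a-hexahydronaphthalen-1(4H)-one (6β-hydroxy, labdane numbering)
Conditions: NaBH4, CeCl3·7H2O, MeOH, −40 °C
Reagents that add atoms: none
Why: Luche 1,2-reduction should take the C6 ketone, which is more electrophilic and less hindered than the vinylogous-ester C9 carbonyl, and hydride attacks from the α face because the β face is blocked by the syn-axial C10 and C4β methyl groups, giving the axial 6β-alcohol.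

Step 7
Reactants: 10 (2Z)-3-methylpent-2-en-4-yn-1-ol
Product: 11 tert-butyldimethyl{[(2Z)-3-methylpent-2-en-4-yn-1-yl]oxy}silane
Conditions: TBSCl, imidazole, CH2Cl2, 0 °C → rt
Reagents that add atoms: tert-butyldimethylsilyl chloride, CC(C)(C)[Si](C)(C)Cl
Why: routine silylation of the primary allylic alcohol, which leaves the Z-alkene untouched.

Step 8
Reactants: 11 tert-butyldimethyl{[(2Z)-3-methylpent-2-en-4-yn-1-yl]oxy}silane
Product: 12 tert-butyldimethyl{[(2Z)-3-methylpenta-2,4-dien-1-yl]oxy}silane
Conditions: H2 (1 atm), Pd/CaCO3 poisoned with Pb(OAc)2, quinoline, hexane, rt, stopped at one equivalent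
Reagents that add atoms: none
Why: semi-hydrogenation of the terminal alkyne over poisoned palladium gives the vinyl group without touching the trisubstituted Z-alkene.

Step 9
Reactants: 12 tert-butyldimethyl{[(2Z)-3-methylpenta-2,4-dien-1-yl]oxy}silane
Product: 14 tert-butyl{[(2Z)-5-iodo-3-methylpent-2-en-1-yl]oxy}dimethylsilane, via B-alkyl-9-borabicyclo[3.3.1]nonane 13 (not isolated)
Conditions: 9-BBN-H, THF, 0 °C → rt; then NaOMe/MeOH, I2, 0 °C
Reagents that add atoms: iodine, II
Why: 9-BBN-H hydroborates only the monosubstituted vinyl group with boron on the terminal carbon, and base-induced iodinolysis cleaves the primary exocyclic B–C bond to the homoallylic iodide.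

Step 10
Reactants: 9 (4S,4aS,8aS)-4-hydroxy-3-methoxy-2,5,5,8a-tetramethyl-4a,5,6,7,8,8a-hexahydronaphthalen-1(4H)-one; 14 tert-butyl{[(2Z)-5-iodo-3-methylpent-2-en-1-yl]oxy}dimethylsilane
Product: 17 (4S,4aS,8aS)-1-[(3Z)-5-(tert-butyldimethylsilyloxy)-3-methylpent-3-en-1-yl]-3-methoxy-2,5,5,8a-tetramethyl-1,4,4a,5,6,7,8,8a-octahydronaphthalene-1,4-diol (C9 carbinol; side chain expected α), via lithium alkoxide 15 (not isolated), via homoallylic organolithium 16 (not isolated)
Conditions: 14, t-BuLi (2.1 equiv), Et2O–pentane, −78 °C; 9, LiN(SiMe3)2 (1.05 equiv), THF, −78 °C; combine, −78 → 0 °C; aq. NH4Cl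
Reagents that add atoms: none
Why: iodine–lithium exchange gives a primary alkyllithium that adds 1,2 to the non-enolisable vinylogous-ester carbonyl C9 (first half of a Stork–Danheiser sequence) while the C6 hydroxyl is masked as its lithium alkoxide; the C9 configuration (attack anti to the C10 methyl expected) is lost in step 11.

Step 11
Reactants: 17 C9 carbinol from step 10
Product: 18 (1S,4aS,8aS)-1-hydroxy-4-[(3Z)-5-hydroxy-3-methylpent-3-en-1-yl]-3,4a,8,8-tetramethyl-4a,5,6,7,8,8a-hexahydronaphthalen-2(1H)-one ((13Z)-6β,15-dihydroxylabda-8,13-dien-7-one)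
Conditions: 2 M aq. HCl, THF, 0 °C → rt
Reagents that add atoms: water, O
Why: acid hydrolysis of the methyl enol ether with loss of the tertiary C9 hydroxyl (Stork–Danheiser 1,3-carbonyl transposition) gives the C7 ketone conjugated to the new tetrasubstituted C8=C9 bond, and the same acid removes the primary silyl ether.

Step 12
Reactants: 18 (13Z)-6β,15-dihydroxylabda-8,13-dien-7-one
Product: 19 (1S,2S,4aS,8aS)-4-[(3Z)-5-hydroxy-3-methylpent-3-en-1-yl]-3,4a,8,8-tetramethyl-1,2,4a,5,6,7,8,8a-octahydronaphthalene-1,2-diol ((13Z)-labda-8,13-diene-6β,7α,15-triol)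
Conditions: Me4NBH(OAc)3, MeCN–AcOH, −20 °C → rt
Reagents that add atoms: none
Why: hydroxyl-directed triacetoxyborohydride reduction, in which the axial 6β-hydroxyl binds boron and delivers hydride to the β face of the adjacent C7 ketone, should give the trans-diaxial 6β,7α-diol, and the reagent does not touch the alkenes.

Step 13
Reactants: 19 (13Z)-labda-8,13-diene-6β,7α,15-triol
Product: 20 (13Z)-6β-hydroxylabda-8,13-diene-7α,15-diyl diacetate (target)
Conditions: Ac2O (2.2 equiv), pyridine, 0 °C → rt
Reagents that add atoms: acetic anhydride, CC(=O)OC(C)=O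
Why: acetylation should take the primary C15 and the allylic C7 hydroxyls, while the axial 6β-hydroxyl, syn-diaxial to the C10 and C4β methyl groups, is too hindered to react under these conditions.

**Compound list**

1 | 2,6-dimethyl-1,4-benzoquinone | CC1=CC(=O)C=C(C)C1=O | starting material
2 | rac-1,3-dimethyl-7-oxabicyclo[4.1.0]hept-3-ene-2,5-dione (racemic, cis-fused oxirane) | CC1=CC(=O)C2OC2(C)C1=O | intermediate
3 | 3-hydroxy-2,6-dimethyl-1,4-benzoquinone | CC1=CC(=O)C(O)=C(C)C1=O | intermediate
4 | 2-methoxy-3,5-dimethyl-1,4-benzoquinone | COC1=C(C)C(=O)C(C)=CC1=O | intermediate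
5 | 4-methylpenta-1,3-diene | C=CC=C(C)C | starting material
6 | (4aS,8aR)-2-methoxy-3,4a,8,8-tetramethyl-4a,5,8,8a-tetrahydronaphthalene-1,4-dione | O=C1C(C)=C(OC)C(=O)[C@@H]2C(C)(C)C=CC[C@]12C | intermediate
7 | (4aS,8aR)-2-methoxy-3,4a,8,8-tetramethyl-4a,5,6,7,8,8a-hexahydronaphthalene-1,4-dione (cis-fused) | O=C1C(C)=C(OC)C(=O)[C@@H]2C(C)(C)CCC[C@]12C | intermediate (not isolated)
8 | (4aS,8aS)-2-methoxy-3,4a,8,8-tetramethyl-4a,5,6,7,8,8a-hexahydronaphthalene-1,4-dione (trans-fused) | O=C1C(C)=C(OC)C(=O)[C@H]2C(C)(C)CCC[C@]12C | intermediate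
9 | (4S,4aS,8aS)-4-hydroxy-3-methoxy-2,5,5,8a-tetramethyl-4a,5,6,7,8,8a-hexahydronaphthalen-1(4H)-one | O=C1C(C)=C(OC)[C@@H](O)[C@H]2C(C)(C)CCC[C@]12C | intermediate
10 | (2Z)-3-methylpent-2-en-4-yn-1-ol | OC/C=C(/C)C#C | starting material
11 | tert-butyldimethyl{[(2Z)-3-methylpent-2-en-4-yn-1-yl]oxy}silane | CC(C)(C)[Si](C)(C)OC/C=C(/C)C#C | intermediate
12 | tert-butyldimethyl{[(2Z)-3-methylpenta-2,4-dien-1-yl]oxy}silane | CC(C)(C)[Si](C)(C)OC/C=C(/C)C=C | intermediate
13 | 9-[(3Z)-5-(tert-butyldimethylsilyloxy)-3-methylpent-3-en-1-yl]-9-borabicyclo[3.3.1]nonane | CC(C)(C)[Si](C)(C)OC/C=C(/C)CCB1C2CCCC1CCC2 | intermediate (not isolated)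
14 | tert-butyl{[(2Z)-5-iodo-3-methylpent-2-en-1-yl]oxy}dimethylsilane | CC(C)(C)[Si](C)(C)OC/C=C(/C)CCI | intermediate
15 | lithium alkoxide of 9 (O6–Li) | O=C1C(C)=C(OC)[C@@H](O[Li])[C@H]2C(C)(C)CCC[C@]12C | intermediate (not isolated)
16 | [(3Z)-5-(tert-butyldimethylsilyloxy)-3-methylpent-3-en-1-yl]lithium | CC(C)(C)[Si](C)(C)OC/C=C(/C)CC[Li] | intermediate (not isolated)
17 | (4S,4aS,8aS)-1-[(3Z)-5-(tert-butyldimethylsilyloxy)-3-methylpent-3-en-1-yl]-3-methoxy-2,5,5,8a-tetramethyl-1,4,4a,5,6,7,8,8a-octahydronaphthalene-1,4-diol (C9 as expected from α-face attack) | CC(C)(C)[Si](C)(C)OC/C=C(/C)CC[C@]1(O)C(C)=C(OC)[C@@H](O)[C@H]2C(C)(C)CCC[C@]12C | intermediate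
18 | (13Z)-6β,15-dihydroxylabda-8,13-dien-7-one | OC/C=C(/C)CCC1=C(C)C(=O)[C@@H](O)[C@H]2C(C)(C)CCC[C@]12C | intermediate
19 | (13Z)-labda-8,13-diene-6β,7α,15-triol | OC/C=C(/C)CCC1=C(C)[C@H](O)[C@@H](O)[C@H]2C(C)(C)CCC[C@]12C | intermediate
20 | (13Z)-6β-hydroxylabda-8,13-diene-7α,15-diyl diacetate | CC(=O)OC/C=C(/C)CCC1=C(C)[C@H](OC(C)=O)[C@@H](O)[C@H]2C(C)(C)CCC[C@]12C | target

**Step count and risks**

Total steps: 13. Longest linear sequence: 10 (steps 1–6 and 10–13); the side chain takes steps 7–9.

Steps most likely to fail:

1. Step 4. The diene may react too slowly because its cis-methyl terminus disfavours the s-cis conformer, it may oligomerise under the cationic Lewis acid or leak into stepwise [2+2] or ene pathways, and regiocontrol would be lost if the acid bound the C9 carbonyl. The fallback sets out from 4 and replaces the diene by a strain-activated diene of the same carbon pattern. Wittig olefination of acrolein with the ylide of cyclopropyltriphenylphosphonium bromide (KOtBu, THF) gives allylidenecyclopropane F1, whose tied-back terminus lacks the cis-methyl clash and gains strain relief on cycloaddition. Cycloaddition with 4 under the same catalyst should give the spiro-cyclopropane adduct F2. Hydrogenation over PtO2 in AcOH then saturates C2=C3 and cleaves the distal cyclopropane bond to the gem-dimethyl group. This comes back to the route at 7, which is epimerised to 8 with DBU as in step 5.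

2. Step 10. 1,2-Addition to the C9 carbonyl, flanked by the quaternary C10 and the methyl-bearing C8, may be slower than decay of the organolithium. The fallback sets out from 9 and 11 and uses a slimmer sp nucleophile. Deprotonation of 11 (n-BuLi, THF, −78 °C) gives the lithium acetylide F3, which is added to alkoxide 15 to give the propargylic carbinol F4. The acid treatment of step 11 converts F4 into the ynenone diol F5. Diimide (2-nitrobenzenesulfonyl hydrazide, Et3N, CH2Cl2) then saturates the C11–C12 triple bond in preference to the tri- and tetrasubstituted alkenes. This comes back to the route at 18.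

3. Step 12. Facial selectivity may be poor if external hydride attack on the open α face outruns delivery from the 6β-hydroxyl, which would give the 7β-alcohol. The fallback sets out from 18, accepts α-face reduction and corrects C7 by substitution. NaBH4/CeCl3·7H2O in MeOH gives (13Z)-labda-8,13-diene-6β,7β,15-triol F6. A Mitsunobu reaction (PPh3, diisopropyl azodicarboxylate, AcOH, THF) then esterifies the primary C15 hydroxyl and inverts the allylic C7 centre to the 7α-acetate, while the hindered 6β-hydroxyl stays free. This comes back to the route at 20.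

**Further compounds**

F1 | step 4 | allylidenecyclopropane (prop-2-en-1-ylidenecyclopropane) | C=CC=C1CC1
F2 | step 4 | cis-fused spiro-cyclopropane adduct of 4 and F1 (cyclopropane at C4, C2=C3, 5β-H, 10β-CH3) | O=C1C(C)=C(OC)C(=O)[C@@H]2C3(CC3)C=CC[C@]12C
F3 | step 10 | lithium acetylide of 11 | CC(C)(C)[Si](C)(C)OC/C=C(/C)C#C[Li]
F4 | step 10 | C9 propargylic carbinol from 15 and F3 | CC(C)(C)[Si](C)(C)OC/C=C(/C)C#C[C@]1(O)C(C)=C(OC)[C@@H](O)[C@H]2C(C)(C)CCC[C@]12C
F5 | step 10 | (13Z)-6β,15-dihydroxylabda-8,13-dien-11-yn-7-one | OC/C=C(/C)C#CC1=C(C)C(=O)[C@@H](O)[C@H]2C(C)(C)CCC[C@]12C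
F6 | step 12 | (13Z)-labda-8,13-diene-6β,7β,15-triol | OC/C=C(/C)CCC1=C(C)[C@@H](O)[C@@H](O)[C@H]2C(C)(C)CCC[C@]12C
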